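**Retrosynthetic overview**

1. The plan rests on ring B (C1, C5–C10): the oxygen on C6 and the C8=C9 unsaturation (the later epoxide) are separated only by the methylene C7, and C10 is bonded to the quaternary C1 of ring A (C1–C5). This is the pattern left by a [3,3] shift of a 1-oxy-1-cyclopentenyl-2-vinylcyclopropane.
2. Target ⇒ (debenzylation, C6–OH-directed epoxidation, Evans–Tishchenko acylation/reduction) β-hydroxy ketone 18 ⇒ silylene enol ether 15.
3. 15 ⇒ (open C1–C10, restore C6–C8) cis-divinylcyclopropane 14, in which O4 and O6 are tied by a diisopropylsilylene so that only the cyclopropane matched to C4 can rearrange.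
4. 14 ⇒ Simmons–Smith reaction of the (E)-silyl enol ether of an α-ethynyl ketone (C7 from CH2I2, C8–C10 from 3-bromobut-1-yne) on the ring A enal obtained from (S)-terpinen-4-ol by ozonolysis and aldol condensation.
5. Ring order (forward): ring A (step 2), cyclopropane (step 6, temporary), silylene ring (step 8, temporary), ring B (step 10), oxirane (step 13).

Key step: step 10

Remark: atoms are numbered C1–C10 as in the bicyclic core (C1 quaternary CH3 carbon, C4 ester carbon, C5 ring-fusion CH, C6 carbinol, C8/C9 epoxide carbons) and β is the face of the C1 methyl group. Read this way the target is the 4β-ester, 5α-H, 6α-OH, 8α,9α-epoxide. 3-Bromobut-1-yne is used as the racemate.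

**Step 1**
Reactants: 1 (S)-terpinen-4-ol
Product: 3 (3S)-3-hydroxy-6-oxo-3-(propan-2-yl)heptanal, via ozonide 2 (not isolated)
Conditions: O3, CH2Cl2, −78 °C; then Me2S, −78 °C to rt
Reagents that add atoms: ozone, [O-][O+]=O
Why: Ozonolysis with reductive work-up cleaves the only C=C bond to the keto aldehyde (in equilibrium with its cyclic hemiketal), and the carbinol centre C4 is not touched.

**Step 2**
Reactants: 3 (3S)-3-hydroxy-6-oxo-3-(propan-2-yl)heptanal
Product: 4 (5R)-5-hydroxy-2-methyl-5-(propan-2-yl)cyclopent-1-ene-1-carbaldehyde (ring A; the CHO carbon is C6)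
Conditions: piperidine (0.3 equiv), AcOH (0.3 equiv), PhMe, 50 °C
Reagents that add atoms: none
Why: Amine–acid-catalysed intramolecular aldol condensation, in which the enamine of the aldehyde attacks the methyl ketone (5-enolexo closure) and water is lost to give the tetrasubstituted enal, as known for 6-oxoheptanals from 1-methylcyclohexene terpenes; C4 is not involved.

**Step 3**
Reactants: 4 the ring A hydroxy enal; 5 3-bromobut-1-yne
Product: 6 1-[5-hydroxy-2-methyl-5-(propan-2-yl)cyclopent-1-en-1-yl]-2-methylbut-3-yn-1-ol (C4 as in 4; mixture at C6 and C8)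
Conditions: 5 (3 equiv), Zn dust (4 equiv), THF, 0 °C to rt; aq. NH4Cl
Reagents that add atoms: 3-bromobut-1-yne (5), CC(Br)C#C
Why: Barbier-type propargylation, in which the allenylzinc bromide formed in the flask adds through its γ-carbon (SE2') to the aldehyde and gives the homopropargylic alcohol with a terminal alkyne; the free C4 hydroxyl only consumes reagent, and the new centres C6 and C8 need no control because both become trigonal in steps 4 and 5.

**Step 4**
Reactants: 6 the homopropargylic diol
Product: 7 1-[5-hydroxy-2-methyl-5-(propan-2-yl)cyclopent-1-en-1-yl]-2-methylbut-3-yn-1-one (C4 as in 4; C8 epimers)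
Conditions: Dess–Martin periodinane (1.3 equiv), CH2Cl2, 0 °C to rt
Reagents that add atoms: none
Why: Dess–Martin oxidation of the secondary carbinol; the tertiary C4 hydroxyl cannot be oxidised, and the base-free medium should keep the β,γ-alkynyl ketone from isomerising to the allenyl ketone.

**Step 5**
Reactants: 7 the hydroxy ynone
Product: 9 (E)-bis(trimethylsilyl) dienol ether, C4–OSiMe3 and C6(OSiMe3)=C8(CH3)–C≡CH with OSiMe3 cis to CH3 and cyclopentenyl cis to ethynyl, via C4 silyl ether 8 (not isolated)
Conditions: Me3SiOTf (2.5 equiv), Et3N (3.5 equiv), CH2Cl2, −78 to 0 °C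
Reagents that add atoms: trimethylsilyl trifluoromethanesulfonate, C[Si](C)(C)OS(=O)(=O)C(F)(F)F
Why: Silylation of the tertiary hydroxyl followed by soft enolisation (silyl triflate–amine) towards C8, the only and doubly activated α-position; the (E) geometry is expected because the slim linear ethynyl group, not the methyl group, takes the position cis to the bulky cyclopentenyl group that is twisted out of the enol ether plane (least allylic 1,3-strain), and this geometry later places cyclopentenyl and vinyl cis on the cyclopropane.

**Step 6**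
Reactants: 9 the (E)-dienol ether; 10 diiodomethane
Product: 11 1-cyclopentenyl-2-ethynyl-2-methyl-1-(trimethylsilyloxy)cyclopropane with C4–OSiMe3 (cyclopentenyl and ethynyl cis, OSiMe3 and CH3 cis; C6 and C8 as in the SMILES)
Conditions: Et2Zn (2 equiv), 10 (2 equiv), CH2Cl2, 0 °C; pyridine, then aq. NaHCO3
Reagents that add atoms: diiodomethane (10), ICI
Why: Furukawa-type Simmons–Smith cyclopropanation, in which the zinc carbenoid adds suprafacially to the electron-rich tetrasubstituted silyl enol ether (alkyne inert, tetrasubstituted ring A alkene shielded by C4 and C6), so the cis relations of step 5 are kept; the face relative to the remote C4 centre is not under firm control, the isomer drawn is the one that fits the later tether, and its mirror-configured partner at C6/C8 is removed after step 8 or stays behind unrearranged in step 10.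

**Step 7**
Reactants: 11 the bis(silyl) ethynylcyclopropane
Product: 12 1-[5-hydroxy-2-methyl-5-(propan-2-yl)cyclopent-1-en-1-yl]-2-ethynyl-2-methylcyclopropan-1-ol (configuration as in 11)
Conditions: Bu4NF (2.4 equiv), AcOH (2.4 equiv), THF, 0 °C
Reagents that add atoms: none
Why: Fluoride desilylation buffered with acetic acid cleaves both trimethylsilyl ethers while avoiding the free cyclopropanolate (fragmentation towards the propargylic anion) and strong acid (ring expansion of the 1-alkenylcyclopropanol).

**Step 8**
Reactants: 12 the cyclopropane-1,3-diol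
Product: 13 O4,O6-di(propan-2-yl)silylene acetal of 12 (six-membered 1,3-dioxa-2-silinane fused to ring A at C4–C5 and spiro to the cyclopropane at C6; ethynyl on C8)
Conditions: iPr2Si(OTf)2 (1.1 equiv), 2,6-lutidine (3 equiv), CH2Cl2 (0.01 M), −78 to 0 °C
Reagents that add atoms: di(propan-2-yl)silanediyl bis(trifluoromethanesulfonate), CC(C)[Si](OS(=O)(=O)C(F)(F)F)(OS(=O)(=O)C(F)(F)F)C(C)C
Why: Silylene acetal formation of a 1,3-diol with a dialkylsilyl bis(triflate), which is reactive enough for two tertiary hydroxyls; in the matched isomer only the C7 methylene comes near the C1 methyl group, whereas the mismatched isomer would have to eclipse quaternary C8 with it and should close poorly.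

**Step 9**
Reactants: 13 the ethynyl silylene acetal
Product: 14 O4,O6-di(propan-2-yl)silylene-bridged cis-1-cyclopentenyl-2-methyl-2-vinylcyclopropane (key-step precursor; configuration as in 13)
Conditions: H2 (1 atm), Pd/CaCO3 poisoned with Pb(OAc)2 (Lindlar catalyst), quinoline, EtOAc, 20 °C
Reagents that add atoms: none
Why: Lindlar semihydrogenation reduces the terminal alkyne to the vinyl group; the tetrasubstituted ring A alkene and the cyclopropane are not attacked and no stereocentre changes.

**Step 10**
Reactants: 14 the silylene-bridged cis-divinylcyclopropane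
Product: 15 tricyclic silylene enol ether: ring A fused to the new ring B (C5=C6 as part of the 4H-1,3,2-dioxasiline, C8=C9 alkene, quaternary C1 with CH3 cis to the C4 oxygen)
Conditions: PhMe (0.02 M, degassed), 100 °C, sealed tube
Reagents that add atoms: none
Why: On heating, the cis-1-cyclopentenyl-2-vinylcyclopropane should undergo the concerted [3,3] sigmatropic shift (divinylcyclopropane–cycloheptadiene Cope rearrangement) through a boat transition state in which the C1=C5 and C9=C10 double bonds both lie over the three-membered ring; the C6–C8 bond breaks, C1–C10 forms, and C5=C6 (as the cyclic silyl enol ether) and C8=C9 appear. The closest known reaction is the thermal rearrangement of 1-siloxy-cis-1,2-dialkenylcyclopropanes, including 2-methylcycloalkenyl cases that build a hydroazulene with an angular methyl group on a quaternary carbon. Ring B closes in one step as a seven-membered ring by ring expansion of the cyclopropane, through bonding between the alkene termini C1 and C10 and driven by release of ring strain. The only new stereocentre, C1, is set by chirality transfer from C6 and C8: C10 can reach C1 only on the face of ring A on which C8 sits, and the silylene, which holds O6 on the face of ring A that carries O4, places C8 and therefore C10 on the isopropyl face, so that the C1 methyl group ends cis to the C4 oxygen. The step needs the cis-dialkenyl arrangement, secured by the (E)-enol ether of step 5 and the stereospecific steps 6 and 9, and the matched relation of the cyclopropane to C4, secured by the tether, which fixes the reactive s-cis rotamer and leaves the C6–C8 bond of a mismatched isomer in the nodal plane of the C1=C5 π bond, where it cannot give the C1 epimer. The C1 methyl group is the inward substituent and must pass the endo hydrogen of C7, which raises the barrier above that of simple divinylcyclopropanes; the donor oxygen on C6 and the pre-organisation by the silylene are expected to keep the temperature near 100 °C.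

**Step 11**
Reactants: 15 the silylene enol ether
Product: 18 4β-hydroxy-5α-H-dauc-8-en-6-one (trans-fused β-hydroxy ketone), via enolate 16 (not isolated), via fluorosilyl ketone 17 (not isolated)
Conditions: Bu4NF (2.5 equiv), AcOH (3 equiv), THF, −20 °C to rt
Reagents that add atoms: none
Why: Fluoride desilylation of the silyl enol ether with kinetic C-protonation: fluoride attacks silicon and expels the enolate oxygen as the better leaving group, acetic acid protonates C5 at once, expected on the α face because the β face is flanked by the C1 methyl group and the O–SiF(iPr)2 group just released on C4 (trans ring fusion), and further fluoride removes the fluorosilyl group; equilibrating base is avoided because it would move the C8=C9 double bond into conjugation with the C6 ketone.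

**Step 12**
Reactants: 18 the β-hydroxy ketone; 19 4-(benzyloxy)-3-methoxybenzaldehyde
Product: 20 4β-[4-(benzyloxy)-3-methoxybenzoyloxy]-5α-H-dauc-8-en-6α-ol
Conditions: 19 (5 equiv), SmI2 (0.3 equiv), THF, −10 °C
Reagents that add atoms: 4-(benzyloxy)-3-methoxybenzaldehyde (19), COc1cc(C=O)ccc1OCc1ccccc1
Why: Evans–Tishchenko reduction: the C4 hydroxyl adds to the aldehyde at the trivalent samarium alkoxide catalyst (formed from SmI2, divalent samarium, and the aldehyde) and the bound hemiacetal passes its hydride through a six-membered transition state to the β face of the C6 carbonyl, the face of O4, so that C6–OH ends α (1,3-anti) while the aroyl group stays on the tertiary C4 oxygen, which spares a separate acylation of this hindered hydroxyl.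

**Step 13**
Reactants: 20 the homoallylic alcohol ester
Product: 21 4β-[4-(benzyloxy)-3-methoxybenzoyloxy]-8α,9α-epoxy-5α-H-daucan-6α-ol
Conditions: VO(acac)2 (0.05 equiv), t-BuOOH (1.5 equiv, in decane), CH2Cl2, 0 °C to rt
Reagents that add atoms: tert-butyl hydroperoxide, CC(C)(C)OO
Why: Hydroxyl-directed epoxidation: the vanadium alkoxide of the homoallylic C6 hydroxyl delivers the peroxide oxygen to the C8=C9 bond on its own (α) face, giving the 8α,9α-epoxide cis to C6–OH; the acylated C4 oxygen and the benzyl aryl ether do not interfere.

**Step 14**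
Reactants: 21 the benzyl-protected epoxy ester
Product: 22 CNP0315707.1 (4β-vanilloyloxy-8α,9α-epoxy-5α-H-daucan-6α-ol)
Conditions: H2 (1 atm), Pd/C (10 %), EtOAc, 20 °C
Reagents that add atoms: none
Why: Hydrogenolysis of the benzyl aryl ether under neutral conditions frees the phenol without acyl shift from the tertiary to the neighbouring secondary oxygen and without opening the trisubstituted epoxide; no C=C bond is left to reduce.

**Compound list**

1 | (S)-terpinen-4-ol | O[C@@]1(C(C)C)CCC(C)=CC1 | starting material
2 | secondary ozonide of 1 (1,2,4-trioxolane across the former C=C) | O[C@@]1(C(C)C)CCC2(C)OOC(C1)O2 | intermediate (not isolated)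
3 | (3S)-3-hydroxy-6-oxo-3-(propan-2-yl)heptanal | O[C@@](CC=O)(C(C)C)CCC(C)=O | intermediate
4 | (5R)-5-hydroxy-2-methyl-5-(propan-2-yl)cyclopent-1-ene-1-carbaldehyde | O[C@@]1(C(C)C)CCC(C)=C1C=O | intermediate
5 | 3-bromobut-1-yne (racemic) | CC(Br)C#C | starting material
6 | 1-[5-hydroxy-2-methyl-5-(propan-2-yl)cyclopent-1-en-1-yl]-2-methylbut-3-yn-1-ol (C4 as in 4; mixture at C6, C8) | O[C@@]1(C(C)C)CCC(C)=C1C(O)C(C)C#C | intermediate
7 | 1-[5-hydroxy-2-methyl-5-(propan-2-yl)cyclopent-1-en-1-yl]-2-methylbut-3-yn-1-one (C4 as in 4; C8 epimers) | O[C@@]1(C(C)C)CCC(C)=C1C(=O)C(C)C#C | intermediate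
8 | C4-O-trimethylsilyl ether of 7 | C[Si](C)(C)O[C@@]1(C(C)C)CCC(C)=C1C(=O)C(C)C#C | intermediate (not isolated)
9 | (E)-bis(trimethylsilyl) dienol ether (OSiMe3 on C6 cis to CH3 on C8) | C[Si](C)(C)O[C@@]1(C(C)C)CCC(C)=C1/C(O[Si](C)(C)C)=C(/C)C#C | intermediate
10 | diiodomethane | ICI | starting material
11 | bis(trimethylsilyl) ether of the cis-1-cyclopentenyl-2-ethynyl-2-methylcyclopropan-1-ol | C[Si](C)(C)O[C@@]1(C(C)C)CCC(C)=C1[C@]2(O[Si](C)(C)C)C[C@]2(C)C#C | intermediate
12 | 1-[5-hydroxy-2-methyl-5-(propan-2-yl)cyclopent-1-en-1-yl]-2-ethynyl-2-methylcyclopropan-1-ol (cyclopentenyl and ethynyl cis) | O[C@@]1(C(C)C)CCC(C)=C1[C@]2(O)C[C@]2(C)C#C | intermediate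
13 | O4,O6-di(propan-2-yl)silylene acetal of 12 | CC(C)[Si]1(C(C)C)O[C@@]2(C(C)C)CCC(C)=C2[C@]3(O1)C[C@]3(C)C#C | intermediate
14 | O4,O6-di(propan-2-yl)silylene-bridged cis-1-cyclopentenyl-2-methyl-2-vinylcyclopropane (key-step precursor) | CC(C)[Si]1(C(C)C)O[C@@]2(C(C)C)CCC(C)=C2[C@]3(O1)C[C@]3(C)C=C | intermediate
15 | tricyclic silylene enol ether (C5=C6 enol ether, C8=C9 alkene, quaternary C1; key-step product) | CC(C)[Si]1(C(C)C)O[C@@]2(C(C)C)CC[C@]3(C)CC=C(C)CC(O1)=C32 | intermediate
16 | tetrabutylammonium C5=C6 enolate with C4–O–SiF(iPr)2 | CC(C)[Si](F)(C(C)C)O[C@@]1(C(C)C)CC[C@]2(C)CC=C(C)CC([O-])=C21.CCCC[N+](CCCC)(CCCC)CCCC | intermediate (not isolated)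
17 | C4-O-[fluorodi(propan-2-yl)silyl] ether of 18 | CC(C)[Si](F)(C(C)C)O[C@@]1(C(C)C)CC[C@]2(C)CC=C(C)CC(=O)[C@H]21 | intermediate (not isolated)
18 | 4β-hydroxy-5α-H-dauc-8-en-6-one | O[C@@]1(C(C)C)CC[C@]2(C)CC=C(C)CC(=O)[C@H]21 | intermediate
19 | 4-(benzyloxy)-3-methoxybenzaldehyde | COc1cc(C=O)ccc1OCc1ccccc1 | starting material
20 | 4β-[4-(benzyloxy)-3-methoxybenzoyloxy]-5α-H-dauc-8-en-6α-ol | COc1cc(C(=O)O[C@@]2(C(C)C)CC[C@]3(C)CC=C(C)C[C@H](O)[C@H]32)ccc1OCc1ccccc1 | intermediate
21 | 4β-[4-(benzyloxy)-3-methoxybenzoyloxy]-8α,9α-epoxy-5α-H-daucan-6α-ol | COc1cc(C(=O)O[C@@]2(C(C)C)CC[C@]3(C)C[C@@H]4O[C@]4(C)C[C@H](O)[C@H]32)ccc1OCc1ccccc1 | intermediate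
22 | CNP0315707.1 | COc1cc(C(=O)O[C@@]2(C(C)C)CC[C@]3(C)C[C@@H]4O[C@]4(C)C[C@H](O)[C@H]32)ccc1O | target

Total step count: 14. Longest linear sequence: 14 steps (from 1).

**Steps most likely to fail**

Step 10. The [3,3] shift may be slow because the C1 methyl group has to pass the endo hydrogen of C7 in the boat, so that homolysis of the weakened C6–C8 bond or loss of the silylene could overtake it. The fallback replaces thermal activation by oxyanion acceleration and sets out from 14, freed of any mismatched isomer by chromatography at the stage of 13. MeLi (THF, −78 °C) attacks silicon and releases the lithium 1-cyclopentenyl-2-vinylcyclopropan-1-olate F1 with a methyldi(propan-2-yl)silyl ether on O4. As a 3-oxido-1,5-diene, F1 should undergo the anionic oxy-Cope shift below 0 °C to the lithium enolate F2. Acetic acid at −78 °C should give the silyl-protected trans-fused ketone F3, and HF·pyridine in THF returns to the route at 18.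

Step 12. Addition of the hindered tertiary hydroxyl to the aldehyde may be too slow, so that retro-aldol opening of ring A at the samarium alkoxide, acyl transfer to the new secondary oxygen, or pinacol coupling of 19 takes over. The fallback separates reduction and acylation and sets out from 18. Me4NBH(OAc)3 in AcOH/MeCN at −20 °C (hydroxyl-directed intramolecular hydride delivery) should give the 4β,6α-diol F4. Et3SiCl and imidazole should silylate only the secondary hydroxyl to give F5. The tertiary hydroxyl is then acylated with 4-(benzyloxy)-3-methoxybenzoyl chloride F6 (from the commercial acid and (COCl)2) under DMAP/Et3N in ClCH2CH2Cl at 70 °C to give ester F7. HF·pyridine removes the silyl group and returns to the route at 20.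

Step 6. The carbenoid may add mainly to the enol ether face that gives the mismatched cyclopropane, and this material is lost at steps 8–10. The fallback replaces the undirected addition by a hydroxyl-directed one and sets out from 7. KN(SiMe3)2 (1.0 equiv) followed by t-BuMe2SiOTf (1.0 equiv) at −78 °C should silylate only the enolate oxygen and give the (E)-tert-butyldimethylsilyl dienol ether F8 with a free C4 hydroxyl. Et2Zn (2.2 equiv) turns this hydroxyl into its zinc alkoxide, which binds the carbenoid from CH2I2 and delivers the methylene to the face it can reach when the small oxygen, not the isopropyl group, lies next to the ethynyl group (alkoxide-directed Simmons–Smith reaction), giving cyclopropane F9. Bu4NF/AcOH returns to the route at 12.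

**Further compounds**

F1 | step 10 | lithium cis-1-cyclopentenyl-2-methyl-2-vinylcyclopropan-1-olate with C4–O–SiMe(iPr)2 | CC(C)[Si](C)(C(C)C)O[C@@]1(C(C)C)CCC(C)=C1[C@]2([O-])C[C@]2(C)C=C.[Li+]
F2 | step 10 | lithium C5=C6 enolate of the ring-expanded ketone with C4–O–SiMe(iPr)2 | CC(C)[Si](C)(C(C)C)O[C@@]1(C(C)C)CC[C@]2(C)CC=C(C)CC([O-])=C21.[Li+]
F3 | step 10 | C4-O-[methyldi(propan-2-yl)silyl] ether of 18 | CC(C)[Si](C)(C(C)C)O[C@@]1(C(C)C)CC[C@]2(C)CC=C(C)CC(=O)[C@H]21
F4 | step 12 | 5α-H-dauc-8-ene-4β,6α-diol | O[C@@]1(C(C)C)CC[C@]2(C)CC=C(C)C[C@H](O)[C@H]21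
F5 | step 12 | 6α-(triethylsilyloxy)-5α-H-dauc-8-en-4β-ol | O[C@@]1(C(C)C)CC[C@]2(C)CC=C(C)C[C@H](O[Si](CC)(CC)CC)[C@H]21
F6 | step 12 | 4-(benzyloxy)-3-methoxybenzoyl chloride | COc1cc(C(Cl)=O)ccc1OCc1ccccc1
F7 | step 12 | 4β-[4-(benzyloxy)-3-methoxybenzoyloxy]-6α-(triethylsilyloxy)-5α-H-dauc-8-ene | COc1cc(C(=O)O[C@@]2(C(C)C)CC[C@]3(C)CC=C(C)C[C@H](O[Si](CC)(CC)CC)[C@H]32)ccc1OCc1ccccc1
F8 | step 6 | (E)-tert-butyldimethylsilyl dienol ether of 7 with free C4 hydroxyl | O[C@@]1(C(C)C)CCC(C)=C1/C(O[Si](C)(C)C(C)(C)C)=C(/C)C#C
F9 | step 6 | C6-O-tert-butyldimethylsilyl ether of 12 | O[C@@]1(C(C)C)CCC(C)=C1[C@]2(O[Si](C)(C)C(C)(C)C)C[C@]2(C)C#C
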